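Count the nucleophile and the count closes at every moment: what you charged is what stays free, plus what went into product, plus what sits as protonated nucleophile, plus what the protic impurity quenched. Across these flasks the electrophile and nucleophile charges stay the same; the impurity changes, and you stop at 8.0 min.

the same everywhere: electrophile 0.69 M

| flask | nucleophile | protic impurity | remark | time |
|---|---|---|---|---|
| summer | 3 equiv | 0.065 M | run made earlier |  |
| midnight | 3 equiv | 1.2 M | run made earlier |  |
| ochre | 3.00 equiv | 0.0500 M |  | 8.0 min |
| amber | 3.00 equiv | 0.100 M |  | 8.0 min |
| green | 3.00 equiv | 0.200 M |  | 8.0 min |
| violet | 3.00 equiv | 0.400 M |  | 8.0 min |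
| blue | 3.00 equiv | 0.800 M |  | 8.0 min |

| run | time / min | product / % | electrophile / % |
|---|---|---|---|
| summer | 0.333 | 3.7 | 96.2 |
| summer | 1.00 | 11.0 | 90.6 |
| summer | 2.00 | 17.6 | 82.4 |
| summer | 3.00 | 24.8 | 75.7 |
| summer | 4.00 | 31.3 | 68.6 |
| midnight | 0.333 | 2.9 | 97.5 |
| midnight | 0.667 | 4.3 | 95.5 |
| midnight | 1.00 | 6.9 | 93.2 |
| midnight | 2.00 | 11.9 | 88.8 |
| midnight | 4.00 | 17.5 | 82.5 |

(readings scatter by 0.5 percentage points)

- reactions considered so far: nucleophile + acid set free <-> protonated nucleophile; nucleophile + protic impurity -> quenched reagent; electrophile + nucleophile -> acid set free + product
- "hardly changes" means that all values lie within two and a half points (for a concentration: within two and a half percent of the largest)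

- amount of product at the end, in percent of the electrophile charged for ochre, amber, green, violet, blue, in this order
- how that number moves from the first to the last of them (hardly changes / falls, then rises / rises, then falls / falls all the way / rises all the way)

Take the charged nucleophile less the charged protic impurity, 2.02 M in ochre, and call it the budget. I charge each product two from it, one bonded and one tied up by the acid set free, so once the quench is over free nucleophile is the budget minus 2[product]. The midnight run tests that. Its budget is 0.870 M, and the summer budget of 2.00 M gives, through the integrated second-order law at 4.00 min, a rate constant reading of 0.0531 /M/min. With that reading, the midnight slope from 2.00 min to 4.00 min implies 0.618 M free nucleophile. Two per product predicts 0.667 M, one per product 0.769 M, so I keep two.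

Now draw the curve. It starts at a slope of k times the full nucleophile charge, 0.110 /min of the electrophile charged. Then comes a knee as the quench ends: the midnight slope drops from 0.0871 /min over the first reading to 0.0280 /min after 2.00 min. Watch for that knee in blue, whose quench takes 38.6% of the nucleophile charged, against 2.42% in ochre. Past it the slope is k times the budget less what product has spent, times the fraction of electrophile left; with the whole electrophile still counted and no product yet, that is 0.107 /min in ochre and 0.0675 /min in blue. The level differs too. The ochre budget exceeds twice the electrophile, but the blue budget of 1.27 M falls short of it: at two per product it pays for 92.0% of the electrophile charged. At 8.0 min my integration gives 49.7% for ochre and 34.5% for blue.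

The forecast differs slightly from those two, with 49%, 48%, 46.5%, 43%, 35%, and the shape falls all the way. Its ground: “More impurity only removes nucleophile, so yield falls steadily, and fastest at the high end.”

The flasks give 49.1%, 48.2%, 46.5%, 42.9%, 35.0%: falls all the way.

    nucleophile + acid set free ⇌ protonated nucleophile, settled at all times (K = 690 /M)
    nucleophile + protic impurity → quenched reagent (k = 1.20 /M/min)
    electrophile + nucleophile → acid set free + product (k = 0.0520 /M/min)

In ochre, half of the quench up to 8.0 min is done by 0.284 min and half of the product-forming turnover up to then by 2.94 min, ten times as late, and by 4.00 min the quench has >99.9% of its turnover up to 8.0 min behind it. Take two per product from the budget at 8.0 min: ochre keeps 64.9% of its nucleophile free against the flask's 65%, and blue keeps 38.0% against the flask's 38%.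

(All runs were computed on assumed constants; scatter was added.)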